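**Plan**
- Retrosynthesis: remove the phenol benzyl group; take the C5–C6 epoxide back to the alkene (oxygen delivered by the 8-OH); take C8–OH/C8a–H back to a C8=C8a alkene and the ester back to the C1 carbinol; then cut C4–C5 and C6–C7 together.
- Enabling feature: in the seven-membered ring the two-carbon unit C5/C6 lies between two CH2 groups, C4 (on the quaternary ring-fusion carbon C3a) and C7 (on the carbinol carbon C8). The chain C7–C8–C8a–C3a–C4 is therefore the five-carbon unit of a vinylcyclopropane (cyclopropane C8a/C3a/C4 fused to the cyclopentane, vinyl = C8=C7) and C5/C6 is an alkyne: a rhodium-catalysed (5+2) cycloaddition.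
- Helper: a Me3Si group on the alkyne fixes its orientation, shields C5=C6 during the hydroboration and is then removed by protodesilylation.
- Forward order: cyclopentenol, then the cyclopropane (bicyclo[3.1.0]hexane), then the C1 carbinol, then the seven-membered ring, then C8/C8a, then the epoxide.
- Stereochemistry: a CBS reduction sets a carbinol that directs the Simmons–Smith reaction (fixes C3a); exo epoxidation and hydride opening set C1; hydroboration anti to the angular methyl sets C8 and C8a; hydroxyl-directed epoxidation sets C5 and C6.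

Key step: step 9

Assumption: the ester is taken on the tertiary C1 oxygen as drawn, so no strongly basic step follows the unveiling of the 8-OH (a 1→8 acyl shift is conceivable); hydroazulenes carry azulene locants (C1 isopropyl carbinol, C3a methyl-bearing fusion carbon, C5/C6 epoxide, C8 secondary carbinol, C8a fusion CH), α is the face of 8a-H and β the face of the C3a methyl.

Step 1
Reactants: 1 2-bromo-3-methylcyclopent-2-en-1-one
Product: 2 (R)-2-bromo-3-methylcyclopent-2-en-1-ol
Conditions: (S)-Me-CBS oxazaborolidine (10 mol%), BH3·SMe2, THF, −20 °C; MeOH, aqueous work-up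
Reagents that add atoms: none
Why: Corey–Bakshi–Shibata reduction, in which the (S)-oxazaborolidine–borane complex treats the bromoalkenyl side as the large group and delivers hydride to one carbonyl face, setting the (R)-carbinol that later steers the cyclopropanation.

Step 2
Reactants: 2 (R)-2-bromo-3-methylcyclopent-2-en-1-ol; 3 2-ethenyl-4,4,5,5-tetramethyl-1,3,2-dioxaborolane
Product: 4 (R)-2-ethenyl-3-methylcyclopent-2-en-1-ol
Conditions: Pd(dppf)Cl2 (5 mol%), K2CO3, dioxane/H2O, 80 °C
Reagents that add atoms: none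
Why: Suzuki–Miyaura coupling of the alkenyl bromide with the vinylboronate, which tolerates the free allylic alcohol and does not involve the stereocentre.

Step 3
Reactants: 4 (R)-2-ethenyl-3-methylcyclopent-2-en-1-ol
Product: 5 (1R,2R,5R)-1-ethenyl-5-methylbicyclo[3.1.0]hexan-2-ol (OH cis to the cyclopropane CH2)
Conditions: Et2Zn (1.5 equiv), CH2I2 (1.5 equiv), CH2Cl2, −10 °C
Reagents that add atoms: diiodomethane ICI
Why: Hydroxyl-directed Simmons–Smith (Furukawa) cyclopropanation, in which the zinc alkoxide delivers CH2 to the allylic, tetrasubstituted ring alkene on the face of the OH (the homoallylic, less electron-rich vinyl group should be left), setting C1 and C5.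

Step 4
Reactants: 5 (1R,2R,5R)-1-ethenyl-5-methylbicyclo[3.1.0]hexan-2-ol
Product: 6 (1R,5R)-1-ethenyl-5-methylbicyclo[3.1.0]hexan-2-one
Conditions: (n-Pr4N)RuO4 (5 mol%), NMO, 4 Å MS, CH2Cl2, rt
Reagents that add atoms: none
Why: Ley–Griffith oxidation of the secondary cyclopropylcarbinol under neutral conditions; the carbinol centre has done its directing work and is cleared while both cyclopropane centres remain.

Step 5
Reactants: 6 (1R,5R)-1-ethenyl-5-methylbicyclo[3.1.0]hexan-2-one
Product: 8 (1R,5R)-1-ethenyl-5-methylbicyclo[3.1.0]hex-2-en-2-yl trifluoromethanesulfonate, via potassium enolate 7 (not isolated)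
Conditions: KHMDS, THF, −78 °C; PhNTf2, −78 °C to 0 °C
Reagents that add atoms: N-phenylbis(trifluoromethanesulfonimide) O=S(=O)(N(c1ccccc1)S(=O)(=O)C(F)(F)F)C(F)(F)F
Why: Enolate formation can occur only toward C3 because C1 is quaternary, and O-triflation then gives the enol triflate regiospecifically.

Step 6
Reactants: 8 (1R,5R)-1-ethenyl-5-methylbicyclo[3.1.0]hex-2-en-2-yl trifluoromethanesulfonate
Product: 9 (1R,5R)-1-ethenyl-5-methyl-2-(propan-2-yl)bicyclo[3.1.0]hex-2-ene
Conditions: Fe(acac)3 (5 mol%), i-PrMgCl, THF/NMP, −30 °C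
Reagents that add atoms: isopropylmagnesium chloride CC(C)[Mg]Cl
Why: Iron-catalysed Kumada-type cross-coupling of an alkenyl triflate with a secondary alkyl Grignard reagent, fast at low temperature so that isomerisation of the isopropyl group and attack on the vinylcyclopropane should not compete.

Step 7
Reactants: 9 (1R,5R)-1-ethenyl-5-methyl-2-(propan-2-yl)bicyclo[3.1.0]hex-2-ene
Product: 10 exo-2,3-epoxide of 9 (2,3-epoxy-1-ethenyl-5-methyl-2-(propan-2-yl)bicyclo[3.1.0]hexane, epoxide oxygen trans to the cyclopropane CH2)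
Conditions: DMDO (1.05 equiv), acetone, −20 °C
Reagents that add atoms: dimethyldioxirane CC1(C)OO1
Why: Electrophilic epoxidation by the dioxirane should pick the electron-rich trisubstituted ring alkene over the vinyl group and attack the exo face, because the endo hydrogen of the cyclopropane CH2 covers the other face; this places the C2 oxygen trans to the cyclopropane, and neutral conditions protect the cyclopropyl-substituted epoxide.

Step 8
Reactants: 10 exo-2,3-epoxide of 9
Product: 11 (1R,2R,5R)-1-ethenyl-5-methyl-2-(propan-2-yl)bicyclo[3.1.0]hexan-2-ol (OH trans to the cyclopropane CH2, isopropyl cis to it)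
Conditions: LiEt3BH, THF, 0 °C to rt
Reagents that add atoms: none
Why: SN2 opening of the epoxide by the borohydride at the secondary, less hindered C3 leaves the tertiary C2–O bond untouched, so the carbinol keeps the exo oxygen.

Step 9
Reactants: 11 (1R,2R,5R)-1-ethenyl-5-methyl-2-(propan-2-yl)bicyclo[3.1.0]hexan-2-ol; 12 trimethyl(prop-1-yn-1-yl)silane
Product: 13 (1R,3aR)-3a,6-dimethyl-1-(propan-2-yl)-5-(trimethylsilyl)-1,2,3,3a,4,7-hexahydroazulen-1-ol
Conditions: [Rh(CO)2Cl]2 (5 mol%), 12 (3 equiv), ClCH2CH2Cl, 80 °C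
Reagents that add atoms: none
Why: Monovalent rhodium opens the vinyl-conjugated C1–C6 bond of the 1-vinylbicyclo[3.1.0]hexane to a σ-alkyl/π-allyl rhodacyclohexene, the alkyne inserts at the allyl terminus and C(sp2)–C(sp3) reductive elimination follows; the closest known reaction type is the rhodium-catalysed intermolecular (5+2) cycloaddition of vinylcyclopropanes with alkynes. The seven-membered ring is closed as a (5+2) cycloaddition onto the intact cyclopentane (C7, C8, C8a, C3a and C4 from 11, C5 and C6 from 12), not by an exo or endo closure of a chain. No new stereocentre arises because C8a becomes sp2; the quaternary C3a keeps the configuration given by the cyclopropanation since none of its bonds is broken, and C1 is untouched. The first selectivity needed is cleavage of C1–C6 and not C1–C5: C5 is quaternary, and the primary Rh–CH2 so formed has no β-hydrogen, which shuts off diene formation by β-hydride elimination. The second is the orientation of the alkyne: the Me3Si group should stay on the rhodium-bound carbon, distal to the first-formed C–C bond, so that C–CH3 joins the vinyl terminus (C7) and C–Si joins the cyclopropane CH2 (C4). The silyl group is a helper that also shields C5=C6 in step 11 and leaves in step 12.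

Step 10
Reactants: 13 (1R,3aR)-3a,6-dimethyl-1-(propan-2-yl)-5-(trimethylsilyl)-1,2,3,3a,4,7-hexahydroazulen-1-ol; 14 4-(benzyloxy)benzoyl chloride
Product: 16 (1R,3aR)-3a,6-dimethyl-1-(propan-2-yl)-5-(trimethylsilyl)-1,2,3,3a,4,7-hexahydroazulen-1-yl 4-(benzyloxy)benzoate, via lithium alkoxide 15 (not isolated)
Conditions: n-BuLi, THF, −78 °C; 14, −78 °C to 0 °C
Reagents that add atoms: none
Why: Acylation of the lithium alkoxide of the hindered tertiary allylic alcohol with the aroyl chloride puts the ester on O1 while no other hydroxyl exists; C1 is not touched.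

Step 11
Reactants: 16 (1R,3aR)-3a,6-dimethyl-1-(propan-2-yl)-5-(trimethylsilyl)-1,2,3,3a,4,7-hexahydroazulen-1-yl 4-(benzyloxy)benzoate
Product: 18 (1R,3aR,8S,8aS)-8-hydroxy-3a,6-dimethyl-1-(propan-2-yl)-5-(trimethylsilyl)-1,2,3,3a,4,7,8,8a-octahydroazulen-1-yl 4-(benzyloxy)benzoate, via alkylborane 17 (not isolated)
Conditions: BH3·THF, THF, 0 °C to rt; then NaBO3·4H2O, H2O, rt
Reagents that add atoms: sodium perborate [Na+].[Na+].O[B-]1(O)OO[B-](O)(O)OO1
Why: Brown hydroboration–oxidation adds H to C8a and B to the less substituted C8 in a syn fashion; with the isopropyl group pseudo-equatorial, the angular C3a methyl and the C1 aroyloxy group are pseudo-axial on the β face on both sides of C8a, so borane should add from the α face and retentive oxidation gives the 8α-OH/8aα-H pair of the trans-fused system, while the tetrasubstituted vinylsilane is too hindered to react and the mild perborate spares the ester.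

Step 12
Reactants: 18 (1R,3aR,8S,8aS)-8-hydroxy-3a,6-dimethyl-1-(propan-2-yl)-5-(trimethylsilyl)-1,2,3,3a,4,7,8,8a-octahydroazulen-1-yl 4-(benzyloxy)benzoate
Product: 19 (1R,3aR,8S,8aS)-8-hydroxy-3a,6-dimethyl-1-(propan-2-yl)-1,2,3,3a,4,7,8,8a-octahydroazulen-1-yl 4-(benzyloxy)benzoate
Conditions: p-TsOH·H2O (20 mol%), MeCN/H2O, 40 °C
Reagents that add atoms: none
Why: Protodesilylation by ipso protonation at C5, which passes through a β-silyl-stabilised tertiary cation at C6 and loses silicon to water, so the double bond stays at C5=C6; the mild acid should leave the tertiary ester and the benzyl ether.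

Step 13
Reactants: 19 (1R,3aR,8S,8aS)-8-hydroxy-3a,6-dimethyl-1-(propan-2-yl)-1,2,3,3a,4,7,8,8a-octahydroazulen-1-yl 4-(benzyloxy)benzoate
Product: 20 (1R,3aR,5S,6R,8S,8aS)-5,6-epoxy-8-hydroxy-3a,6-dimethyl-1-(propan-2-yl)decahydroazulen-1-yl 4-(benzyloxy)benzoate
Conditions: VO(acac)2 (5 mol%), t-BuOOH, CH2Cl2, 0 °C to rt
Reagents that add atoms: tert-butyl hydroperoxide CC(C)(C)OO
Why: Vanadium-catalysed epoxidation directed by the homoallylic 8α-hydroxyl delivers oxygen to the α face of the only remaining alkene, giving the 5α,6α-epoxide cis to the 8-OH under neutral conditions that keep the ester on O1.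

Step 14
Reactants: 20 (1R,3aR,5S,6R,8S,8aS)-5,6-epoxy-8-hydroxy-3a,6-dimethyl-1-(propan-2-yl)decahydroazulen-1-yl 4-(benzyloxy)benzoate
Product: 21 (1R,3aR,5S,6R,8S,8aS)-5,6-epoxy-8-hydroxy-3a,6-dimethyl-1-(propan-2-yl)decahydroazulen-1-yl 4-hydroxybenzoate
Conditions: H2 (1 atm), 10% Pd/C, EtOAc, rt
Reagents that add atoms: none
Why: Hydrogenolysis of the aryl benzyl ether under neutral conditions; no alkene remains, and the trialkyl epoxide, the non-benzylic tertiary ester and the free 8-OH should be unaffected, so no acyl shift is triggered.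

**Compound list**
1 | 2-bromo-3-methylcyclopent-2-en-1-one | CC1=C(Br)C(=O)CC1 | starting material
2 | (R)-2-bromo-3-methylcyclopent-2-en-1-ol | O[C@@H]1CCC(C)=C1Br | intermediate
3 | 2-ethenyl-4,4,5,5-tetramethyl-1,3,2-dioxaborolane | C=CB1OC(C)(C)C(C)(C)O1 | starting material
4 | (R)-2-ethenyl-3-methylcyclopent-2-en-1-ol | O[C@@H]1CCC(C)=C1C=C | intermediate
5 | (1R,2R,5R)-1-ethenyl-5-methylbicyclo[3.1.0]hexan-2-ol | O[C@@H]1CC[C@]2(C)C[C@@]21C=C | intermediate
6 | (1R,5R)-1-ethenyl-5-methylbicyclo[3.1.0]hexan-2-one | O=C1CC[C@]2(C)C[C@@]21C=C | intermediate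
7 | potassium (1R,5R)-1-ethenyl-5-methylbicyclo[3.1.0]hex-2-en-2-olate | [K+].[O-]C1=CC[C@]2(C)C[C@@]21C=C | intermediate
8 | (1R,5R)-1-ethenyl-5-methylbicyclo[3.1.0]hex-2-en-2-yl trifluoromethanesulfonate | O=S(=O)(OC1=CC[C@]2(C)C[C@@]21C=C)C(F)(F)F | intermediate
9 | (1R,5R)-1-ethenyl-5-methyl-2-(propan-2-yl)bicyclo[3.1.0]hex-2-ene | CC(C)C1=CC[C@]2(C)C[C@@]21C=C | intermediate
10 | exo-2,3-epoxide of 9 (oxygen trans to the cyclopropane CH2) | CC(C)[C@]12O[C@H]1C[C@]3(C)C[C@@]32C=C | intermediate
11 | (1R,2R,5R)-1-ethenyl-5-methyl-2-(propan-2-yl)bicyclo[3.1.0]hexan-2-ol | CC(C)[C@]1(O)CC[C@]2(C)C[C@@]21C=C | intermediate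
12 | trimethyl(prop-1-yn-1-yl)silane | CC#C[Si](C)(C)C | starting material
13 | (1R,3aR)-3a,6-dimethyl-1-(propan-2-yl)-5-(trimethylsilyl)-1,2,3,3a,4,7-hexahydroazulen-1-ol | CC(C)[C@]1(O)CC[C@]2(C)CC([Si](C)(C)C)=C(C)CC=C21 | intermediate
14 | 4-(benzyloxy)benzoyl chloride | O=C(Cl)c1ccc(OCc2ccccc2)cc1 | starting material
15 | lithium alkoxide of 13 | [Li+].CC(C)[C@]1([O-])CC[C@]2(C)CC([Si](C)(C)C)=C(C)CC=C21 | intermediate
16 | (1R,3aR)-3a,6-dimethyl-1-(propan-2-yl)-5-(trimethylsilyl)-1,2,3,3a,4,7-hexahydroazulen-1-yl 4-(benzyloxy)benzoate | CC(C)[C@]1(OC(=O)c3ccc(OCc4ccccc4)cc3)CC[C@]2(C)CC([Si](C)(C)C)=C(C)CC=C21 | intermediate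
17 | 8α-boranyl-8aα-H monoalkylborane from 16 (configuration at C8 and C8a as in 18) | CC(C)[C@]1(OC(=O)c3ccc(OCc4ccccc4)cc3)CC[C@]2(C)CC([Si](C)(C)C)=C(C)C[C@H](B)[C@H]21 | intermediate
18 | (1R,3aR,8S,8aS)-8-hydroxy-3a,6-dimethyl-1-(propan-2-yl)-5-(trimethylsilyl)-1,2,3,3a,4,7,8,8a-octahydroazulen-1-yl 4-(benzyloxy)benzoate | CC(C)[C@]1(OC(=O)c3ccc(OCc4ccccc4)cc3)CC[C@]2(C)CC([Si](C)(C)C)=C(C)C[C@H](O)[C@H]21 | intermediate
19 | (1R,3aR,8S,8aS)-8-hydroxy-3a,6-dimethyl-1-(propan-2-yl)-1,2,3,3a,4,7,8,8a-octahydroazulen-1-yl 4-(benzyloxy)benzoate | CC(C)[C@]1(OC(=O)c3ccc(OCc4ccccc4)cc3)CC[C@]2(C)CC=C(C)C[C@H](O)[C@H]21 | intermediate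
20 | (1R,3aR,5S,6R,8S,8aS)-5,6-epoxy-8-hydroxy-3a,6-dimethyl-1-(propan-2-yl)decahydroazulen-1-yl 4-(benzyloxy)benzoate | CC(C)[C@]1(OC(=O)c3ccc(OCc4ccccc4)cc3)CC[C@]2(C)C[C@@H]5O[C@]5(C)C[C@H](O)[C@H]21 | intermediate
21 | (1R,3aR,5S,6R,8S,8aS)-5,6-epoxy-8-hydroxy-3a,6-dimethyl-1-(propan-2-yl)decahydroazulen-1-yl 4-hydroxybenzoate | CC(C)[C@]1(OC(=O)c2ccc(O)cc2)CC[C@]2(C)C[C@@H]3O[C@]3(C)C[C@H](O)[C@H]21 | target

**Count and risks**
Total step count: 14. Longest linear sequence: 14 steps (1 to 21); 3, 12 and 14 are bought.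

Most likely to fail:

1. Step 9. The cycloaddition may stall because ring opening and insertion are slow with the hindered silylalkyne, or the alkyne may insert in both orientations. The fallback sets out from 11 and comes back at 19. It exchanges steric for electronic control by using the acceptor alkyne 1-(phenylsulfonyl)prop-1-yne (CC#CS(=O)(=O)c1ccccc1) under the same rhodium catalysis; acceptor alkynes are the most reactive two-carbon partners and the sulfonyl group should sit on the rhodium-bound carbon. This should give the C5-phenylsulfonyl analogue of 13, sulfonyl dienol F1. Acylation with n-BuLi and 14 gives the sulfonyl diene ester F2. Hydroboration–oxidation as in step 11, to which the electron-poor vinyl sulfone is inert, gives the sulfonyl hydroxy ester F3. Reductive desulfonylation (Na(Hg), Na2HPO4, MeOH/THF, −20 °C) then gives 19.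

2. Step 11. Borane may approach from the β face and give the cis-fused 8β-alcohol (poor facial selectivity). The fallback sets out from 13 and comes back at 18, and replaces reagent approach by a directed step and a stereospecific shift. Hydroxyl-directed epoxidation of 13 (VO(acac)2, t-BuOOH) puts oxygen on the β face of C8=C8a, syn to the 1-OH, and gives the 8β,8aβ-epoxy alcohol F4. Acylation (n-BuLi, then 14) gives the epoxy ester F5. Meinwald rearrangement (BF3·OEt2, CH2Cl2, −78 °C) ionises C8a–O and shifts the C8 hydrogen to the α face of C8a, giving the trans-fused 8-ketone F6. Reduction with NaBH4/CeCl3 (MeOH, −78 °C) from the β face, which this scenario has shown to be the open one, gives 18.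

3. Step 12. The acid may ionise the tertiary ester, promote a 1→8 acyl shift or move the new double bond in competition with ipso protonation. The fallback sets out from 18 and comes back at 19 without acid. Ipso-iododesilylation with N-iodosuccinimide (MeCN, 0 °C) gives the C5 vinyl iodide F7, and radical hydrodeiodination (Bu3SnH, AIBN, benzene, 80 °C) gives 19.

Further compounds
F1 | step 9 | C5-phenylsulfonyl analogue of 13 (PhSO2 in place of Me3Si) | CC(C)[C@]1(O)CC[C@]2(C)CC(S(=O)(=O)c3ccccc3)=C(C)CC=C21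
F2 | step 9 | 4-(benzyloxy)benzoate of F1 (C5-phenylsulfonyl analogue of 16) | CC(C)[C@]1(OC(=O)c3ccc(OCc4ccccc4)cc3)CC[C@]2(C)CC(S(=O)(=O)c5ccccc5)=C(C)CC=C21
F3 | step 9 | C5-phenylsulfonyl analogue of 18 (8α-OH, 8aα-H) | CC(C)[C@]1(OC(=O)c3ccc(OCc4ccccc4)cc3)CC[C@]2(C)CC(S(=O)(=O)c5ccccc5)=C(C)C[C@H](O)[C@H]21
F4 | step 11 | 8β,8aβ-epoxide of 13 | CC(C)[C@]1(O)CC[C@]2(C)CC([Si](C)(C)C)=C(C)C[C@H]3O[C@]321
F5 | step 11 | 4-(benzyloxy)benzoate of F4 | CC(C)[C@]1(OC(=O)c4ccc(OCc5ccccc5)cc4)CC[C@]2(C)CC([Si](C)(C)C)=C(C)C[C@H]3O[C@]321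
F6 | step 11 | trans-fused 8-ketone (8aα-H) corresponding to 18 | CC(C)[C@]1(OC(=O)c3ccc(OCc4ccccc4)cc3)CC[C@]2(C)CC([Si](C)(C)C)=C(C)CC(=O)[C@H]21
F7 | step 12 | C5-iodo analogue of 18 (I in place of Me3Si) | CC(C)[C@]1(OC(=O)c3ccc(OCc4ccccc4)cc3)CC[C@]2(C)CC(I)=C(C)C[C@H](O)[C@H]21
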